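The route rests on cutting the sp2–sp3 bond between ring carbon C5 of the 4-hydroxybenzoic acid ring (ortho to the phenol oxygen) and C1' of the ten-carbon side chain. The feature exploited is the unbranched C1'–C2' ethylene link that ends at the methyl-bearing stereocentre C3': it is the anti-Markovnikov hydroboration adduct of a vinyl group. A one-pot 9-BBN hydroboration/B-alkyl Suzuki–Miyaura coupling therefore joins a fully functionalised aryl iodide (hydroxyprenyl arm and carboxylic acid in place) to a (3S)-3-methyl-1,5-dien-4-ol carrying all chain carbons, made by Brown anti-crotylation. The C4' carbinol is then oxidised to the enone and the silyl groups are removed.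

Key step: step 9

Remark on the chemistry: primed locants refer to the ten-carbon side chain; the carbinol centre C4' made in step 3 is sacrificial (oxidised in step 10), and its descriptor changes from R (8) to S (20, 21) only because the CIP ranking of its carbon neighbours changes when the vinyl group becomes CH2CH2.

Step 1
Reactants: 1 2-methylbut-3-en-2-ol; 2 (2E)-but-2-enal (crotonaldehyde)
Product: 3 (2E)-4-hydroxy-4-methylpent-2-enal
Conditions: second-generation Hoveyda–Grubbs catalyst (3 mol%), 1 (3 equiv), CH2Cl2, 40 °C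
Reagents that add atoms: none
Why: Olefin cross-metathesis between the free tertiary allylic alcohol and the enal, two partners that homodimerise slowly, should give the conjugated E-enal under thermodynamic control with loss of propene.

Step 2
Reactants: 3 (2E)-4-hydroxy-4-methylpent-2-enal
Product: 4 (2E)-4-methyl-4-[(triethylsilyl)oxy]pent-2-enal
Conditions: TESOTf, 2,6-lutidine, CH2Cl2, −78 to 0 °C
Reagents that add atoms: triethylsilyl trifluoromethanesulfonate (TESOTf), CC[Si](CC)(CC)OS(=O)(=O)C(F)(F)F
Why: Silyl ether formation with a silyl triflate is the standard way to cap a hindered tertiary alcohol and keeps the hydroxyl from consuming the allylborane of step 3 and the 9-BBN of step 9.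

Step 3
Reactants: 4 (2E)-4-methyl-4-[(triethylsilyl)oxy]pent-2-enal; 5 (2E)-but-2-ene
Product: 8 (3S,4R,5E)-3,7-dimethyl-7-[(triethylsilyl)oxy]octa-1,5-dien-4-ol, via crotylborane 6 (not isolated), via borinate 7 (not isolated)
Conditions: 5, KOt-Bu, n-BuLi, THF, −78 to −45 °C; (−)-Ipc2BOMe [from (+)-α-pinene], −78 °C; BF3·OEt2, then 4, −78 °C; NaOH, H2O2, 0 °C to rt
Reagents that add atoms: none
Why: Brown asymmetric crotylboration, in which the closed chair (Zimmerman–Traxler) transition state turns the E geometry of the crotylborane into the anti relationship and the (1R,2S,3R,5R)-isopinocampheyl groups direct addition to the si face of the aldehyde, should set C3 as S (C4 is R and sacrificial).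

Step 4
Reactants: 9 methyl 4-hydroxy-3-iodobenzoate; 10 3-bromoprop-1-ene (allyl bromide)
Product: 11 methyl 3-iodo-4-(prop-2-en-1-yloxy)benzoate
Conditions: K2CO3, acetone, 56 °C
Reagents that add atoms: none
Why: Williamson ether synthesis of an acidic phenol with an allylic bromide should proceed cleanly at oxygen under carbonate conditions.

Step 5
Reactants: 11 methyl 3-iodo-4-(prop-2-en-1-yloxy)benzoate
Product: 13 methyl 4-hydroxy-3-iodo-5-(prop-2-en-1-yl)benzoate, via dienone 12 (not isolated)
Conditions: N,N-diethylaniline, 190 °C, sealed tube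
Reagents that add atoms: none
Why: Aromatic Claisen rearrangement ([3,3]-sigmatropic shift) can only end productively at the single free ortho carbon, since the other ortho position bears iodine and the para position the ester, and tautomerisation of the dienone restores the phenol.

Step 6
Reactants: 13 methyl 4-hydroxy-3-iodo-5-(prop-2-en-1-yl)benzoate; 14 2-methylprop-2-enal (methacrolein)
Product: 15 methyl 4-hydroxy-3-iodo-5-[(2E)-3-methyl-4-oxobut-2-en-1-yl]benzoate
Conditions: second-generation Hoveyda–Grubbs catalyst (5 mol%), 14 (10 equiv), CH2Cl2, 40 °C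
Reagents that add atoms: none
Why: Olefin cross-metathesis of a terminal allyl group with excess methacrolein should give the trisubstituted enal with the E geometry (formyl group trans to the benzylic carbon) that is strongly favoured thermodynamically.

Step 7
Reactants: 15 methyl 4-hydroxy-3-iodo-5-[(2E)-3-methyl-4-oxobut-2-en-1-yl]benzoate
Product: 17 4-hydroxy-3-[(2E)-4-hydroxy-3-methylbut-2-en-1-yl]-5-iodobenzoic acid, via diol ester 16 (not isolated)
Conditions: NaBH4, CeCl3·7H2O, MeOH, −40 to 0 °C; then 2 M aq LiOH, THF, 50 °C; 1 M HCl to pH 3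
Reagents that add atoms: lithium hydroxide, [Li+].[OH-]
Why: Luche 1,2-reduction of the enal (fast and non-basic, so the ortho phenol does not add to the enal) followed by saponification in the same flask removes the ester while no base-sensitive ketone stereocentre exists yet.

Step 8
Reactants: 17 4-hydroxy-3-[(2E)-4-hydroxy-3-methylbut-2-en-1-yl]-5-iodobenzoic acid
Product: 19 4-[(tert-butyldimethylsilyl)oxy]-3-[(2E)-4-[(tert-butyldimethylsilyl)oxy]-3-methylbut-2-en-1-yl]-5-iodobenzoic acid, via silyl ester 18 (not isolated)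
Conditions: TBSCl (4 equiv), imidazole, DMAP (cat.), DMF, rt to 40 °C; then 5% aq citric acid, THF, rt
Reagents that add atoms: tert-butyldimethylsilyl chloride (TBSCl), CC(C)(C)[Si](C)(C)Cl
Why: Silylation with a silyl chloride and imidazole caps the phenol and the primary allylic alcohol (needed for the chemoselective oxidation of step 10), and the labile silyl ester formed at the same time is hydrolysed by the mild acidic work-up.

Step 9
Reactants: 8 (3S,4R,5E)-3,7-dimethyl-7-[(triethylsilyl)oxy]octa-1,5-dien-4-ol; 19 4-[(tert-butyldimethylsilyl)oxy]-3-[(2E)-4-[(tert-butyldimethylsilyl)oxy]-3-methylbut-2-en-1-yl]-5-iodobenzoic acid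
Product: 21 4-[(tert-butyldimethylsilyl)oxy]-3-[(2E)-4-[(tert-butyldimethylsilyl)oxy]-3-methylbut-2-en-1-yl]-5-[(3S,4S,5E)-4-hydroxy-3,7-dimethyl-7-[(triethylsilyl)oxy]oct-5-en-1-yl]benzoic acid, via alkylborane 20 (not isolated)
Conditions: 8 (1.3 equiv), 9-BBN (0.5 M in THF, 3 equiv), 0 °C to rt; then 19 in degassed 3 M aq K3PO4, Pd(dppf)Cl2·CH2Cl2 (10 mol%), AsPh3 (10 mol%), DMF/THF, rt to 45 °C
Reagents that add atoms: none
Why: 9-BBN adds B–H anti-Markovnikov to the monosubstituted C1=C2 vinyl group of 8 (the C4 hydroxyl is masked in the flask as its borinate, and the E-disubstituted C5=C6 alkene between a carbinol and a quaternary carbon is too hindered to react), and the primary alkylborane 20 is activated by hydroxide/phosphate as a borate. Zerovalent palladium inserts into the C–I bond of 19, the primary alkyl group is transferred to palladium with retention, and reductive elimination forms the bond between ring carbon C5 and C1'; the wide-bite-angle dppf ligand should make reductive elimination faster than β-hydride elimination. The closest known reaction type is the B-alkyl Suzuki–Miyaura coupling of 9-BBN adducts with aryl iodides, which tolerates carboxylates, silyl ethers and allylic oxygen functions. No ring is closed and no stereocentre is formed; C3 (S) is a spectator and cannot epimerise because C4 is still a carbinol and not a ketone. The selectivities needed are hydroboration of one alkene among three (only 8 meets B–H, and only its vinyl group is unhindered) and cross-coupling ahead of protodeboronation, secured by excess borane and by an iodide as the electrophile.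

Step 10
Reactants: 21 4-[(tert-butyldimethylsilyl)oxy]-3-[(2E)-4-[(tert-butyldimethylsilyl)oxy]-3-methylbut-2-en-1-yl]-5-[(3S,4S,5E)-4-hydroxy-3,7-dimethyl-7-[(triethylsilyl)oxy]oct-5-en-1-yl]benzoic acid
Product: 22 4-[(tert-butyldimethylsilyl)oxy]-3-[(2E)-4-[(tert-butyldimethylsilyl)oxy]-3-methylbut-2-en-1-yl]-5-[(3S,5E)-3,7-dimethyl-4-oxo-7-[(triethylsilyl)oxy]oct-5-en-1-yl]benzoic acid
Conditions: Dess–Martin periodinane, NaHCO3, CH2Cl2, 0 °C to rt
Reagents that add atoms: none
Why: Dess–Martin oxidation of the only free hydroxyl, a secondary allylic alcohol, should give the E-enone under buffered, non-enolising conditions that leave the adjacent C3' stereocentre untouched.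

Step 11
Reactants: 22 4-[(tert-butyldimethylsilyl)oxy]-3-[(2E)-4-[(tert-butyldimethylsilyl)oxy]-3-methylbut-2-en-1-yl]-5-[(3S,5E)-3,7-dimethyl-4-oxo-7-[(triethylsilyl)oxy]oct-5-en-1-yl]benzoic acid
Product: 23 4-hydroxy-3-[(2E)-4-hydroxy-3-methylbut-2-en-1-yl]-5-[(3S,5E)-7-hydroxy-3,7-dimethyl-4-oxooct-5-en-1-yl]benzoic acid (target)
Conditions: TBAF, AcOH (1:1, 6 equiv each), THF, 0 °C to rt
Reagents that add atoms: none
Why: Fluoride-mediated desilylation cleaves the aryl and primary tert-butyldimethylsilyl ethers and the tertiary triethylsilyl ether in one operation, and the acetic acid buffer keeps the medium from enolising the α-methyl ketone.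

Compound list
1 | 2-methylbut-3-en-2-ol | C=CC(C)(C)O | starting material
2 | (2E)-but-2-enal | C/C=C/C=O | starting material
3 | (2E)-4-hydroxy-4-methylpent-2-enal | CC(C)(O)/C=C/C=O | intermediate
4 | (2E)-4-methyl-4-[(triethylsilyl)oxy]pent-2-enal | CC[Si](CC)(CC)OC(C)(C)/C=C/C=O | intermediate
5 | (2E)-but-2-ene | C/C=C/C | starting material
6 | [(2E)-but-2-en-1-yl]bis[(1R,2S,3R,5R)-2,6,6-trimethylbicyclo[3.1.1]hept-3-yl]borane | C/C=C/CB([C@@H]1C[C@@H]2C[C@H]([C@H]1C)C2(C)C)[C@@H]1C[C@@H]2C[C@H]([C@H]1C)C2(C)C | intermediate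
7 | (3S,4R,5E)-3,7-dimethyl-7-[(triethylsilyl)oxy]octa-1,5-dien-4-yl bis[(1R,2S,3R,5R)-2,6,6-trimethylbicyclo[3.1.1]hept-3-yl]borinate | C=C[C@H](C)[C@H](OB([C@@H]1C[C@@H]2C[C@H]([C@H]1C)C2(C)C)[C@@H]1C[C@@H]2C[C@H]([C@H]1C)C2(C)C)/C=C/C(C)(C)O[Si](CC)(CC)CC | intermediate
8 | (3S,4R,5E)-3,7-dimethyl-7-[(triethylsilyl)oxy]octa-1,5-dien-4-ol | C=C[C@H](C)[C@H](O)/C=C/C(C)(C)O[Si](CC)(CC)CC | intermediate
9 | methyl 4-hydroxy-3-iodobenzoate | COC(=O)c1ccc(O)c(I)c1 | starting material
10 | 3-bromoprop-1-ene | C=CCBr | starting material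
11 | methyl 3-iodo-4-(prop-2-en-1-yloxy)benzoate | COC(=O)c1ccc(OCC=C)c(I)c1 | intermediate
12 | methyl 5-iodo-4-oxo-3-(prop-2-en-1-yl)cyclohexa-1,5-diene-1-carboxylate | COC(=O)C1=CC(CC=C)C(=O)C(I)=C1 | intermediate
13 | methyl 4-hydroxy-3-iodo-5-(prop-2-en-1-yl)benzoate | COC(=O)c1cc(I)c(O)c(CC=C)c1 | intermediate
14 | 2-methylprop-2-enal | CC(=C)C=O | starting material
15 | methyl 4-hydroxy-3-iodo-5-[(2E)-3-methyl-4-oxobut-2-en-1-yl]benzoate | C/C(=C\Cc1cc(C(=O)OC)cc(I)c1O)C=O | intermediate
16 | methyl 4-hydroxy-3-[(2E)-4-hydroxy-3-methylbut-2-en-1-yl]-5-iodobenzoate | C/C(=C\Cc1cc(C(=O)OC)cc(I)c1O)CO | intermediate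
17 | 4-hydroxy-3-[(2E)-4-hydroxy-3-methylbut-2-en-1-yl]-5-iodobenzoic acid | C/C(=C\Cc1cc(C(=O)O)cc(I)c1O)CO | intermediate
18 | tert-butyldimethylsilyl 4-[(tert-butyldimethylsilyl)oxy]-3-[(2E)-4-[(tert-butyldimethylsilyl)oxy]-3-methylbut-2-en-1-yl]-5-iodobenzoate | C/C(=C\Cc1cc(C(=O)O[Si](C)(C)C(C)(C)C)cc(I)c1O[Si](C)(C)C(C)(C)C)CO[Si](C)(C)C(C)(C)C | intermediate
19 | 4-[(tert-butyldimethylsilyl)oxy]-3-[(2E)-4-[(tert-butyldimethylsilyl)oxy]-3-methylbut-2-en-1-yl]-5-iodobenzoic acid | C/C(=C\Cc1cc(C(=O)O)cc(I)c1O[Si](C)(C)C(C)(C)C)CO[Si](C)(C)C(C)(C)C | intermediate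
20 | 9-[(3S,4S,5E)-4-(9-borabicyclo[3.3.1]nonan-9-yloxy)-3,7-dimethyl-7-[(triethylsilyl)oxy]oct-5-en-1-yl]-9-borabicyclo[3.3.1]nonane | B1(CC[C@H](C)[C@H](OB2C3CCCC2CCC3)/C=C/C(C)(C)O[Si](CC)(CC)CC)C2CCCC1CCC2 | intermediate
21 | 4-[(tert-butyldimethylsilyl)oxy]-3-[(2E)-4-[(tert-butyldimethylsilyl)oxy]-3-methylbut-2-en-1-yl]-5-[(3S,4S,5E)-4-hydroxy-3,7-dimethyl-7-[(triethylsilyl)oxy]oct-5-en-1-yl]benzoic acid | C/C(=C\Cc1cc(C(=O)O)cc(CC[C@H](C)[C@H](O)/C=C/C(C)(C)O[Si](CC)(CC)CC)c1O[Si](C)(C)C(C)(C)C)CO[Si](C)(C)C(C)(C)C | intermediate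
22 | 4-[(tert-butyldimethylsilyl)oxy]-3-[(2E)-4-[(tert-butyldimethylsilyl)oxy]-3-methylbut-2-en-1-yl]-5-[(3S,5E)-3,7-dimethyl-4-oxo-7-[(triethylsilyl)oxy]oct-5-en-1-yl]benzoic acid | C/C(=C\Cc1cc(C(=O)O)cc(CC[C@H](C)C(=O)/C=C/C(C)(C)O[Si](CC)(CC)CC)c1O[Si](C)(C)C(C)(C)C)CO[Si](C)(C)C(C)(C)C | intermediate
23 | 4-hydroxy-3-[(2E)-4-hydroxy-3-methylbut-2-en-1-yl]-5-[(3S,5E)-7-hydroxy-3,7-dimethyl-4-oxooct-5-en-1-yl]benzoic acid | C/C(=C\Cc1cc(C(=O)O)cc(CC[C@H](C)C(=O)/C=C/C(C)(C)O)c1O)CO | target

Total step count: 11. Longest linear sequence: 8 steps (steps 4 to 11, from methyl 4-hydroxy-3-iodobenzoate); the side-chain branch (steps 1 to 3) joins at step 9.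

Steps most likely to fail

Step 9. What may go wrong: slow transmetalation of a borane that carries a neighbouring borinate onto an arylpalladium iodide flanked by a bulky silyloxy group and bearing a carboxylate, so that protodeboronation, β-hydride elimination and base-induced loss of the aryl silyl ether take over. The fallback is a Negishi coupling with the enone already in place; it sets out from 8 and comes back at 22. Compound 8 is hydroborated with 9-BBN and oxidised (NaOH, H2O2) to (3S,4S,5E)-3,7-dimethyl-7-[(triethylsilyl)oxy]oct-5-ene-1,4-diol F1. MnO2 in CH2Cl2 should oxidise only the allylic secondary hydroxyl to (3S,5E)-1-hydroxy-3,7-dimethyl-7-[(triethylsilyl)oxy]oct-5-en-4-one F2. I2, PPh3 and imidazole then give (3S,5E)-1-iodo-3,7-dimethyl-7-[(triethylsilyl)oxy]oct-5-en-4-one F3. Zinc dust and LiCl in THF insert to give iodo[(3S,5E)-3,7-dimethyl-4-oxo-7-[(triethylsilyl)oxy]oct-5-en-1-yl]zinc F4. This is coupled with the silyl ester 18 (isolated by a non-aqueous work-up of step 8) under Pd(OAc)2/SPhos catalysis in THF/NMP to give the tert-butyldimethylsilyl ester of 22 F5. Aqueous citric acid hydrolyses the silyl ester and the route resumes at 22; step 10 is then not needed.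

Step 3. What may go wrong: partial E-to-Z equilibration of the crotylpotassium before it is transferred to boron, or incomplete facial discrimination on the conjugated aldehyde, either of which erodes the configuration at C3. The fallback replaces the stoichiometric chiral borane by a catalytic transfer-hydrogenative crotylation; it sets out from 4, comes back at 8 and makes no new compound (F0). Compound 4 is treated with but-3-en-2-yl acetate, [Ir(cod)Cl]2, one SEGPHOS antipode, 4-cyano-3-nitrobenzoic acid, Cs2CO3 and 2-propanol in THF at 70 °C. The cyclometalated π-crotyl iridium complex should deliver the anti adduct through a closed transition state that does not depend on the geometry of a preformed crotyl metal. The sense of induction of each SEGPHOS antipode is not assigned here; the antipode is chosen as the one that leads to the (3S,4R) series.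

Step 1. What may go wrong: slow, unselective metathesis between two sluggish olefins with catalyst decay, and self-condensation of the free hydroxy enal on concentration. The fallback uses ozonolysis and a Wittig reaction instead of metathesis; it sets out from 1 and comes back at 4. Compound 1 is silylated (TESOTf, 2,6-lutidine) to triethyl[(2-methylbut-3-en-2-yl)oxy]silane F6. Ozonolysis (O3, CH2Cl2, −78 °C; PPh3) gives 2-methyl-2-[(triethylsilyl)oxy]propanal F7. Homologation with (triphenylphosphoranylidene)acetaldehyde in toluene at 80 °C, a stabilised ylide, should give the E-enal 4 directly, so step 2 is also bypassed.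

Further compounds
F1 | step 9 | (3S,4S,5E)-3,7-dimethyl-7-[(triethylsilyl)oxy]oct-5-ene-1,4-diol | OCC[C@H](C)[C@H](O)/C=C/C(C)(C)O[Si](CC)(CC)CC
F2 | step 9 | (3S,5E)-1-hydroxy-3,7-dimethyl-7-[(triethylsilyl)oxy]oct-5-en-4-one | OCC[C@H](C)C(=O)/C=C/C(C)(C)O[Si](CC)(CC)CC
F3 | step 9 | (3S,5E)-1-iodo-3,7-dimethyl-7-[(triethylsilyl)oxy]oct-5-en-4-one | ICC[C@H](C)C(=O)/C=C/C(C)(C)O[Si](CC)(CC)CC
F4 | step 9 | iodo[(3S,5E)-3,7-dimethyl-4-oxo-7-[(triethylsilyl)oxy]oct-5-en-1-yl]zinc | I[Zn]CC[C@H](C)C(=O)/C=C/C(C)(C)O[Si](CC)(CC)CC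
F5 | step 9 | tert-butyldimethylsilyl 4-[(tert-butyldimethylsilyl)oxy]-3-[(2E)-4-[(tert-butyldimethylsilyl)oxy]-3-methylbut-2-en-1-yl]-5-[(3S,5E)-3,7-dimethyl-4-oxo-7-[(triethylsilyl)oxy]oct-5-en-1-yl]benzoate | C/C(=C\Cc1cc(C(=O)O[Si](C)(C)C(C)(C)C)cc(CC[C@H](C)C(=O)/C=C/C(C)(C)O[Si](CC)(CC)CC)c1O[Si](C)(C)C(C)(C)C)CO[Si](C)(C)C(C)(C)C
F0 | step 3 | none | none
F6 | step 1 | triethyl[(2-methylbut-3-en-2-yl)oxy]silane | C=CC(C)(C)O[Si](CC)(CC)CC
F7 | step 1 | 2-methyl-2-[(triethylsilyl)oxy]propanal | O=CC(C)(C)O[Si](CC)(CC)CC
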